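**Strategy.** The cyclohexadienone ring is disconnected across C4–C5 and C1–C6 (C1 = ring carbonyl, C2 = amide carbon, C4 = carbinol carbon, C6 = chlorinated carbon). The C1(=O)–C2(N)=C3–C4(OH)R arc is read as an opened 2-silyloxy-3-amido-5-alkylfuran whose ring oxygen becomes the C4 hydroxyl, and the C5=C6–Cl edge as a chloroacetylene. A Diels–Alder reaction of that furan with enantiopure 1-chlorovinyl p-tolyl sulfoxide (a chiral chloroacetylene equivalent) forms both ring bonds and fixes C4. Desilylative opening of the oxygen bridge and sulfoxide syn-elimination then unveil the chloro-quinol. The furan comes from an isotetronic acid and the separately made dienamide.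

Key step: step 12

Assumption: the sense of induction in steps 1 and 12 is taken as drawn; the pseudoenantiomeric catalyst (DHQ)2AQN and the (S)-vinyl sulfoxide are equally available should either sense prove opposite.

**Route**

Step 1
Reactants: 1 meso-2,4-dimethylglutaric anhydride
Product: 2 (2R,4S)-5-methoxy-2,4-dimethyl-5-oxopentanoic acid
Conditions: MeOH (10 equiv), (DHQD)2AQN (10 mol%), Et2O, −40 °C
Reagents that add atoms: methanol, CO
Why: Cinchona-alkaloid-catalysed desymmetrising alcoholysis of a meso anhydride: the chiral quinuclidine base directs methanol to one enantiotopic carbonyl, which should fix both methyl-bearing stereocentres (2R,4S) in one event.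

Step 2
Reactants: 2 (2R,4S)-5-methoxy-2,4-dimethyl-5-oxopentanoic acid
Product: 3 methyl (2S,4R)-5-hydroxy-2,4-dimethylpentanoate
Conditions: BH3·SMe2, THF, −10 → 0 °C; MeOH quench, aqueous work-up
Reagents that add atoms: none
Why: Chemoselective borane reduction: the free acid (via an acyloxyborane) is reduced much faster than the methyl ester, and neither α-stereocentre is touched.

Step 3
Reactants: 3 methyl (2S,4R)-5-hydroxy-2,4-dimethylpentanoate
Product: 4 methyl (2S,4R)-2,4-dimethyl-5-oxopentanoate
Conditions: Dess–Martin periodinane, NaHCO3, CH2Cl2, 0 °C → rt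
Reagents that add atoms: none
Why: Dess–Martin oxidation under buffered, near-neutral conditions should give the α-branched aldehyde without enolisation of its stereocentre.

Step 4
Reactants: 4 methyl (2S,4R)-2,4-dimethyl-5-oxopentanoate
Product: 5 methyl (2S,4R)-2,4,6-trimethylhept-5-enoate
Conditions: i-PrPPh3I, n-BuLi, THF, 0 °C; then 4, −78 → 0 °C
Reagents that add atoms: isopropyltriphenylphosphonium iodide, CC(C)[P+](c1ccccc1)(c1ccccc1)c1ccccc1.[I-]
Why: Wittig olefination with the non-stabilised isopropylidene ylide at low temperature should convert the aldehyde into the trisubstituted alkene faster than the ylide attacks the ester or epimerises the α-centre.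

Step 5
Reactants: 5 methyl (2S,4R)-2,4,6-trimethylhept-5-enoate
Product: 6 (2S,4R)-2,4,6-trimethylhept-5-enal
Conditions: i-Bu2AlH (1.05 equiv), CH2Cl2, −78 °C; aq. potassium sodium tartrate work-up
Reagents that add atoms: none
Why: Partial reduction of an ester with i-Bu2AlH: the tetrahedral aluminium hemiacetal is stable at −78 °C and releases the aldehyde only on work-up, leaving the alkene and both stereocentres intact.

Step 6
Reactants: 6 (2S,4R)-2,4,6-trimethylhept-5-enal
Product: 7 (2E,4S,6R)-4,6,8-trimethylnona-2,7-dienamide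
Conditions: Ph3P=CHCONH2, CH2Cl2, rt
Reagents that add atoms: 2-(triphenylphosphoranylidene)acetamide, NC(=O)C=P(c1ccccc1)(c1ccccc1)c1ccccc1
Why: Wittig olefination with a stabilised ylide is E-selective, mild enough for the epimerisable α-methyl aldehyde, and installs the primary amide directly.

Step 7
Reactants: 8 methyl 6-oxohexanoate; 9 ethyl 2-(bromomethyl)acrylate
Product: 11 methyl 5-(4-methylidene-5-oxooxolan-2-yl)pentanoate (racemic), via hydroxy diester 10 (not isolated)
Conditions: Zn dust, THF/sat. aq. NH4Cl, rt; then TsOH (cat.), CH2Cl2, rt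
Reagents that add atoms: none
Why: Zinc-mediated Barbier allylation of the aldehyde (chemoselective over the ester) followed by acid-catalysed lactonisation gives the α-methylene-γ-butyrolactone (Dreiding–Schmidt reaction); the new stereocentre is racemic and is erased in step 10.

Step 8
Reactants: 11 methyl 5-(4-methylidene-5-oxooxolan-2-yl)pentanoate
Product: 13 methyl 5-(4-hydroxy-5-oxo-2,5-dihydrofuran-2-yl)pentanoate (racemic; enol form of the 2,3-dione), via spiro ozonide 12 (not isolated)
Conditions: O3, CH2Cl2, −78 °C; then Me2S, −78 °C → rt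
Reagents that add atoms: ozone, [O-][O+]=O
Why: Ozonolysis of the exocyclic alkene with reductive work-up should give the α-keto lactone, which rests as its enol (an isotetronic acid).

Step 9
Reactants: 13 methyl 5-(4-hydroxy-5-oxo-2,5-dihydrofuran-2-yl)pentanoate; 7 (2E,4S,6R)-4,6,8-trimethylnona-2,7-dienamide
Product: 14 methyl 5-[5-oxo-4-{[(2E,4S,6R)-4,6,8-trimethylnona-2,7-dienoyl]amino}-2,5-dihydrofuran-2-yl]pentanoate (both epimers at the lactone carbon)
Conditions: PPTS (10 mol%), toluene, reflux, Dean–Stark trap with 4 Å sieves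
Reagents that add atoms: none
Why: Acid-catalysed dehydrative condensation of an α-keto ester (keto tautomer of 13) with a primary amide should give the conjugated N-acyl enamine, as in dehydroamino-acid synthesis; the lactone stereocentre stays unresolved and irrelevant.

Step 10
Reactants: 14 methyl 5-[5-oxo-4-{[(2E,4S,6R)-4,6,8-trimethylnona-2,7-dienoyl]amino}-2,5-dihydrofuran-2-yl]pentanoate
Product: 15 methyl 5-[5-(tert-butyldimethylsilyloxy)-4-{[(2E,4S,6R)-4,6,8-trimethylnona-2,7-dienoyl]amino}furan-2-yl]pentanoate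
Conditions: TBSOTf (1.2 equiv), Et3N, CH2Cl2, 0 °C; filtered under argon and used at once
Reagents that add atoms: tert-butyldimethylsilyl triflate, CC(C)(C)[Si](C)(C)OS(=O)(=O)C(F)(F)F
Why: Soft enolisation: O-silylation of the lactone carbonyl and loss of the γ-proton are driven by aromatisation to the 2-silyloxyfuran, which removes the unresolved centre.

Step 11
Reactants: 16 (R)-(+)-p-tolyl vinyl sulfoxide
Product: 18 (S)-1-chlorovinyl p-tolyl sulfoxide, via lithiated vinyl sulfoxide 17 (not isolated)
Conditions: LiN(i-Pr)2, THF, −78 °C; then C2Cl6, −78 → −40 °C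
Reagents that add atoms: hexachloroethane, ClC(Cl)(Cl)C(Cl)(Cl)Cl
Why: The sulfinyl group acidifies the α-vinyl proton, so the amide base gives the α-sulfinyl vinyllithium, which hexachloroethane chlorinates with the sulfur stereocentre untouched (the descriptor changes from R to S only through the priority rules).

Step 12
Reactants: 15 methyl 5-[5-(tert-butyldimethylsilyloxy)-4-{[(2E,4S,6R)-4,6,8-trimethylnona-2,7-dienoyl]amino}furan-2-yl]pentanoate; 18 (S)-1-chlorovinyl p-tolyl sulfoxide
Product: 21 methyl 5-[(1R)-3-chloro-1-hydroxy-4-oxo-5-{[(2E,4S,6R)-4,6,8-trimethylnona-2,7-dienoyl]amino}cyclohexa-2,5-dien-1-yl]pentanoate, via oxanorbornene cycloadduct 19 (not isolated), via chlorosulfinyl hydroxy ketone 20 (not isolated)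
Conditions: 18 (1.5 equiv), toluene, 4 Å sieves, 25 → 45 °C; then TBAF/AcOH (1:1), THF, 0 °C; then 70 °C
Reagents that add atoms: none
Why: The electron-rich 2-silyloxyfuran 15 and the captodative vinyl sulfoxide 18 should combine in an asynchronous suprafacial [4+2] cycloaddition in which furan C5 (future C4, para to the silyloxy group and the most nucleophilic terminus) bonds to the CH2 terminus and the silyloxy-bearing furan C2 (future C1) to the chlorinated carbon, giving oxanorbornene 19; fluoride then cleaves the silyl ketal so that the bridge oxygen is released onto C4 as the tertiary hydroxyl (20), and syn-elimination of p-toluenesulfenic acid across C5–C6 gives dienone 21. The closest known reaction types are Diels–Alder reactions of 2-silyloxyfurans with activated alkenes or alkynes that unravel to 4-oxygenated cyclohexenones and phenols, and cycloadditions of enantiopure vinyl sulfoxides used as acetylene equivalents. The six-membered carbocycle is closed by the intermolecular cycloaddition itself, both new bonds (C4–C5 and C1–C6) arising in that one event across a transient oxygen bridge. C4, the only stereocentre that survives, is set by the furan face that is attacked: with the sulfinyl group endo over the amide-bearing edge (N–H···O=S contact), S=O s-cis to the C=C bond and the p-tolyl group turned away from the diene, the (S)-sulfoxide should expose the face that leads to (R)-C4, while the centres at C1, C6 and sulfur are erased in the unravelling. The step needs regioselectivity, endo placement of the sulfinyl group and π-facial selectivity, secured respectively by the matched polarisation of the two partners, by the hydrogen-bonded endo transition state and by the sulfur stereocentre; elimination can only run toward C5 because C1 carries no hydrogen.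

Step 13
Reactants: 21 methyl 5-[(1R)-3-chloro-1-hydroxy-4-oxo-5-{[(2E,4S,6R)-4,6,8-trimethylnona-2,7-dienoyl]amino}cyclohexa-2,5-dien-1-yl]pentanoate
Product: 22 5-[(1R)-3-chloro-1-hydroxy-4-oxo-5-{[(2E,4S,6R)-4,6,8-trimethylnona-2,7-dienoyl]amino}cyclohexa-2,5-dien-1-yl]pentanoic acid (CNP0128873.1)
Conditions: pig liver esterase, phosphate buffer pH 7.2/acetone, 30 °C
Reagents that add atoms: water, O
Why: Esterase-catalysed hydrolysis of a methyl ester at pH 7 (serine-hydrolase acyl-enzyme mechanism) avoids the hydroxide and acid to which the chloro-quinol and the enamide are sensitive; no stereocentre is involved.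

**Compound list**

1 | meso-2,4-dimethylglutaric anhydride, (3R,5S)-3,5-dimethyloxane-2,6-dione | C[C@H]1C[C@@H](C)C(=O)OC1=O | starting material
2 | (2R,4S)-5-methoxy-2,4-dimethyl-5-oxopentanoic acid | OC(=O)[C@H](C)C[C@H](C)C(=O)OC | intermediate
3 | methyl (2S,4R)-5-hydroxy-2,4-dimethylpentanoate | OC[C@H](C)C[C@H](C)C(=O)OC | intermediate
4 | methyl (2S,4R)-2,4-dimethyl-5-oxopentanoate | O=C[C@H](C)C[C@H](C)C(=O)OC | intermediate
5 | methyl (2S,4R)-2,4,6-trimethylhept-5-enoate | CC(C)=C[C@H](C)C[C@H](C)C(=O)OC | intermediate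
6 | (2S,4R)-2,4,6-trimethylhept-5-enal | CC(C)=C[C@H](C)C[C@H](C)C=O | intermediate
7 | (2E,4S,6R)-4,6,8-trimethylnona-2,7-dienamide | CC(C)=C[C@H](C)C[C@H](C)/C=C/C(N)=O | intermediate
8 | methyl 6-oxohexanoate | COC(=O)CCCCC=O | starting material
9 | ethyl 2-(bromomethyl)acrylate | CCOC(=O)C(=C)CBr | starting material
10 | 1-ethyl 9-methyl 4-hydroxy-2-methylidenenonanedioate (racemic, not isolated) | CCOC(=O)C(=C)CC(O)CCCCC(=O)OC | intermediate
11 | methyl 5-(4-methylidene-5-oxooxolan-2-yl)pentanoate (racemic) | COC(=O)CCCCC1CC(=C)C(=O)O1 | intermediate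
12 | spiro 1,2,4-trioxolane (secondary ozonide) of 11 at the exocyclic alkene (not isolated) | COC(=O)CCCCC1CC2(OOCO2)C(=O)O1 | intermediate
13 | methyl 5-(4-hydroxy-5-oxo-2,5-dihydrofuran-2-yl)pentanoate (racemic) | COC(=O)CCCCC1C=C(O)C(=O)O1 | intermediate
14 | methyl 5-[5-oxo-4-{[(2E,4S,6R)-4,6,8-trimethylnona-2,7-dienoyl]amino}-2,5-dihydrofuran-2-yl]pentanoate (both lactone epimers) | COC(=O)CCCCC1C=C(NC(=O)/C=C/[C@@H](C)C[C@@H](C)C=C(C)C)C(=O)O1 | intermediate
15 | methyl 5-[5-(tert-butyldimethylsilyloxy)-4-{[(2E,4S,6R)-4,6,8-trimethylnona-2,7-dienoyl]amino}furan-2-yl]pentanoate | COC(=O)CCCCc1cc(NC(=O)/C=C/[C@@H](C)C[C@@H](C)C=C(C)C)c(O[Si](C)(C)C(C)(C)C)o1 | intermediate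
16 | (R)-(+)-p-tolyl vinyl sulfoxide, 1-[(R)-ethenylsulfinyl]-4-methylbenzene | C=C[S@@](=O)c1ccc(C)cc1 | starting material
17 | (R)-1-lithiovinyl p-tolyl sulfoxide (not isolated) | [Li]C(=C)[S@@](=O)c1ccc(C)cc1 | intermediate
18 | (S)-1-chlorovinyl p-tolyl sulfoxide, 1-[(S)-(1-chloroethenyl)sulfinyl]-4-methylbenzene | C=C(Cl)[S@@](=O)c1ccc(C)cc1 | intermediate
19 | 7-oxabicyclo[2.2.1]heptene cycloadduct of 15 and 18: silyloxy on the ketal bridgehead, adjacent carbon with exo chlorine and endo (S)-p-tolylsulfinyl, methoxycarbonylbutyl chain on the other bridgehead (configured as the carbinol carbon of 22), dienamide on the ring alkene (not isolated) | CC(C)(C)[Si](C)(C)O[C@]12O[C@](CCCCC(=O)OC)(C=C1NC(=O)/C=C/[C@@H](C)C[C@@H](C)C=C(C)C)C[C@]2(Cl)[S@@](=O)c1ccc(C)cc1 | intermediate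
20 | methyl 5-[(1S,5R)-5-chloro-1-hydroxy-5-[(S)-(4-methylphenyl)sulfinyl]-4-oxo-3-{[(2E,4S,6R)-4,6,8-trimethylnona-2,7-dienoyl]amino}cyclohex-2-en-1-yl]pentanoate (not isolated) | CC(C)=C[C@H](C)C[C@H](C)/C=C/C(=O)NC1=C[C@](O)(CCCCC(=O)OC)C[C@](Cl)([S@@](=O)c2ccc(C)cc2)C1=O | intermediate
21 | methyl 5-[(1R)-3-chloro-1-hydroxy-4-oxo-5-{[(2E,4S,6R)-4,6,8-trimethylnona-2,7-dienoyl]amino}cyclohexa-2,5-dien-1-yl]pentanoate | CC(C)=C[C@H](C)C[C@H](C)/C=C/C(=O)NC1=C[C@](O)(CCCCC(=O)OC)C=C(Cl)C1=O | intermediate
22 | 5-[(1R)-3-chloro-1-hydroxy-4-oxo-5-{[(2E,4S,6R)-4,6,8-trimethylnona-2,7-dienoyl]amino}cyclohexa-2,5-dien-1-yl]pentanoic acid | CC(C)=C[C@H](C)C[C@H](C)/C=C/C(=O)NC1=C[C@](O)(CCCCC(=O)O)C=C(Cl)C1=O | target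

**Count.** Total: 13 steps. Longest linear sequence: 10 steps (1–6, 9, 10, 12, 13).

**Steps most likely to fail**

1. Step 12. The furan face may be poorly controlled, because the π-facial choice at the dienophile is coupled to endo versus exo placement of the sulfinyl group, so C4 could form as a mixture. Fallback: control by the sulfur auxiliary is given up and C4 is secured by separation of diastereomers. Setting out from 15 (with 18), the same sequence is run to completion on whatever mixture forms: the stereoisomer mixture of cycloadducts F1 is opened to the stereoisomer mixture of sulfinyl ketones F2 and eliminated, giving 21 together with the (1S)-epimer of 21 F3. Because the amide chain carries two fixed stereocentres, 21 and F3 are diastereomers and should separate by preparative HPLC. The route is re-entered at 21.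

2. Step 9. The strongly enolised keto lactone may condense only slowly with the weakly nucleophilic primary amide, and prolonged acidic heating may isomerise or cyclise the trisubstituted alkene of 7. Fallback: C–N cross-coupling instead of condensation. Setting out from 13, Tf2O and 2,6-lutidine (CH2Cl2, −78 °C) should give the enol triflate methyl 5-[5-oxo-4-(trifluoromethylsulfonyloxy)-2,5-dihydrofuran-2-yl]pentanoate F4. This is coupled with 7 by palladium-catalysed amidation of the enol triflate (Pd2(dba)3, Xantphos, Cs2CO3, 1,4-dioxane, 60 °C), coming back to the route at 14.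

3. Step 13. The esterase may turn the lipophilic ester over slowly, and chemical hydrolysis would expose the chloro-quinol to hydroxide (conjugate addition at C5, then epoxide formation with loss of chloride). Fallback: the ester is cleaved before the quinol exists. Setting out from 14, LiOH (THF/H2O, 0 °C; acidification re-closes the lactone) should give 5-[5-oxo-4-{[(2E,4S,6R)-4,6,8-trimethylnona-2,7-dienoyl]amino}-2,5-dihydrofuran-2-yl]pentanoic acid F5. TBSOTf (2.4 equiv) and Et3N then give the silyl ester silyloxyfuran F6. The sequence of step 12 with 18 runs through the silyl ester cycloadduct F7 and, after fluoride (which also cleaves the silyl ester), the sulfinyl keto acid F8, and should deliver 22 directly.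

**Further compounds**

F1 | step 12 | stereoisomer mixture of the cycloadducts of 15 and 18 (ring centres undefined) | CC(C)(C)[Si](C)(C)OC12OC(CCCCC(=O)OC)(C=C1NC(=O)/C=C/[C@@H](C)C[C@@H](C)C=C(C)C)CC2(Cl)[S@@](=O)c1ccc(C)cc1
F2 | step 12 | stereoisomer mixture of the chlorosulfinyl hydroxy ketones (ring centres undefined) | CC(C)=C[C@H](C)C[C@H](C)/C=C/C(=O)NC1=CC(O)(CCCCC(=O)OC)CC(Cl)([S@@](=O)c2ccc(C)cc2)C1=O
F3 | step 12 | methyl 5-[(1S)-3-chloro-1-hydroxy-4-oxo-5-{[(2E,4S,6R)-4,6,8-trimethylnona-2,7-dienoyl]amino}cyclohexa-2,5-dien-1-yl]pentanoate | CC(C)=C[C@H](C)C[C@H](C)/C=C/C(=O)NC1=C[C@@](O)(CCCCC(=O)OC)C=C(Cl)C1=O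
F4 | step 9 | methyl 5-[5-oxo-4-(trifluoromethylsulfonyloxy)-2,5-dihydrofuran-2-yl]pentanoate (racemic) | COC(=O)CCCCC1C=C(OS(=O)(=O)C(F)(F)F)C(=O)O1
F5 | step 13 | 5-[5-oxo-4-{[(2E,4S,6R)-4,6,8-trimethylnona-2,7-dienoyl]amino}-2,5-dihydrofuran-2-yl]pentanoic acid (both lactone epimers) | OC(=O)CCCCC1C=C(NC(=O)/C=C/[C@@H](C)C[C@@H](C)C=C(C)C)C(=O)O1
F6 | step 13 | tert-butyldimethylsilyl 5-[5-(tert-butyldimethylsilyloxy)-4-{[(2E,4S,6R)-4,6,8-trimethylnona-2,7-dienoyl]amino}furan-2-yl]pentanoate | CC(C)(C)[Si](C)(C)OC(=O)CCCCc1cc(NC(=O)/C=C/[C@@H](C)C[C@@H](C)C=C(C)C)c(O[Si](C)(C)C(C)(C)C)o1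
F7 | step 13 | silyl ester analogue of cycloadduct 19 (same configuration) | CC(C)(C)[Si](C)(C)O[C@]12O[C@](CCCCC(=O)O[Si](C)(C)C(C)(C)C)(C=C1NC(=O)/C=C/[C@@H](C)C[C@@H](C)C=C(C)C)C[C@]2(Cl)[S@@](=O)c1ccc(C)cc1
F8 | step 13 | 5-[(1S,5R)-5-chloro-1-hydroxy-5-[(S)-(4-methylphenyl)sulfinyl]-4-oxo-3-{[(2E,4S,6R)-4,6,8-trimethylnona-2,7-dienoyl]amino}cyclohex-2-en-1-yl]pentanoic acid | CC(C)=C[C@H](C)C[C@H](C)/C=C/C(=O)NC1=C[C@](O)(CCCCC(=O)O)C[C@](Cl)([S@@](=O)c2ccc(C)cc2)C1=O
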